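**Plan**

Numbering for each ring (ring A plain, ring B primed): C1 axis, C2 OH, C3 acetyl, C4 OMe, C5 CH3, C6 OMe.
Cuts, in retrosynthetic order: the two C3–acetyl bonds (Fries, back to the C2 acetates), the two C5–CH3 bonds, then the C1–C1' axis. This leaves two molecules of 3,5-dimethoxyphenol.
Enabling feature: in rings A and B the methyl-bearing C5 lies between the C4 and C6 methoxy oxygens, so in the unmethylated biaryl C5–H is the doubly activated, chelation-ready proton of a 1,3-dimethoxyarene.
Forward: no ring is made. The two purchased benzene rings are joined at C1–C1' by carbamate-directed lithiation and copper-mediated oxidative dimerisation, then C5/C5' are methylated and C3/C3' acetylated, both rings reacting in every operation.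
Stereochemistry: there is no stereocentre. The hindered axis is the only stereogenic element and arises racemic in the achiral coupling.

Key step: step 5

Assumption: the target structure carries no axial descriptor, so racemic contortin is the goal and no resolution is included.

**Step 1**
Reactants: 1 3,5-dimethoxyphenol; 2 N,N-diethylcarbamoyl chloride
Product: 3 3,5-dimethoxyphenyl N,N-diethylcarbamate
Conditions: ClCONEt2, K2CO3, MeCN, reflux
Reagents that add atoms: N,N-diethylcarbamoyl chloride, CCN(CC)C(Cl)=O
Why: O-carbamoylation of a phenol (nucleophilic acyl substitution at the carbamoyl chloride) is routine and installs the strongest oxygen-based director for the lithiation that follows.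

**Step 2**
Reactants: 3 3,5-dimethoxyphenyl N,N-diethylcarbamate (two molecules)
Product: 5 4,4',6,6'-tetramethoxybiphenyl-2,2'-diyl bis(N,N-diethylcarbamate), via aryllithium 4 (not isolated)
Conditions: s-BuLi, TMEDA, THF, −78 °C; then CuCl2·2LiCl (stock solution in THF), −78 °C → rt
Reagents that add atoms: none
Why: Directed ortho-metalation followed by oxidative homocoupling of an aryllithium with divalent copper: the O-carbamate and the neighbouring methoxyl together place lithium on the carbon between them, and the THF-soluble copper salt consumes the aryllithium at −78 °C, below the onset of the anionic ortho-Fries shift, joining two aryl groups at what becomes C1–C1'.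

**Step 3**
Reactants: 5 4,4',6,6'-tetramethoxybiphenyl-2,2'-diyl bis(N,N-diethylcarbamate)
Product: 6 4,4',6,6'-tetramethoxybiphenyl-2,2'-diol
Conditions: LiAlH4, THF, reflux; aqueous acidic work-up
Reagents that add atoms: none
Why: Reductive cleavage of aryl carbamates by hydride (acyl attack, loss of phenoxide, reduction of the formamide to the amine) is standard after directed metalation, and the strong C2 director must be removed here because it would steer the next base to C3.

**Step 4**
Reactants: 6 4,4',6,6'-tetramethoxybiphenyl-2,2'-diol; 7 triisopropylsilyl trifluoromethanesulfonate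
Product: 8 4,4',6,6'-tetramethoxy-2,2'-bis(triisopropylsilyloxy)biphenyl
Conditions: TIPSOTf, 2,6-lutidine, CH2Cl2, 0 °C → rt
Reagents that add atoms: triisopropylsilyl trifluoromethanesulfonate, CC(C)[Si](OS(=O)(=O)C(F)(F)F)(C(C)C)C(C)C
Why: Silylation of phenols with a silyl triflate and a hindered pyridine base is reliable even beside an ortho aryl group, and it turns each C2 oxygen into a bulky, weakly coordinating substituent that survives alkyllithiums.

**Step 5**
Reactants: 8 4,4',6,6'-tetramethoxy-2,2'-bis(triisopropylsilyloxy)biphenyl; 9 iodomethane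
Product: 11 4,4',6,6'-tetramethoxy-5,5'-dimethyl-2,2'-bis(triisopropylsilyloxy)biphenyl, via 5,5'-dilithio biaryl 10 (not isolated)
Conditions: s-BuLi (3 equiv), TMEDA (3 equiv), Et2O, −78 → 0 °C; then MeI (excess), −78 °C → rt
Reagents that add atoms: iodomethane, CI
Why: Twofold directed ortho-metalation and SN2 C-methylation: s-BuLi·TMEDA binds to the C4 and C6 methoxy oxygens of each ring and removes the C5 proton held between them, which both oxygens acidify inductively, and each 2,6-dimethoxyaryllithium carbon of 10 then displaces iodide from MeI to form C5–CH3 and C5'–CH3. The closest known reaction is the C2 lithiation and methylation of 1,3-dimethoxybenzene and of its 4-alkyl and 4-aryl derivatives. No ring is closed and no stereocentre is created, and the racemic axis is untouched. The selectivity needed is C5–H over C3–H, the only other ring proton; it is secured by the C2 triisopropylsilyl ether, whose oxygen is a poor ligand for lithium and whose isopropyl groups crowd C3, so that O-to-C silyl migration, which needs a C3 anion, also has no entry point. The two rings are nearly orthogonal and electronically insulated, so the second deprotonation should be little slower than the first, and excess base with a final warm-up should complete the dianion before the quench. Diethyl ether rather than THF keeps the substrate oxygens as the best ligands for lithium and lengthens the life of the base at the upper temperature.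

**Step 6**
Reactants: 11 4,4',6,6'-tetramethoxy-5,5'-dimethyl-2,2'-bis(triisopropylsilyloxy)biphenyl
Product: 12 4,4',6,6'-tetramethoxy-5,5'-dimethylbiphenyl-2,2'-diol
Conditions: Bu4NF, THF, 0 °C → rt; H2O
Reagents that add atoms: none
Why: Fluoride-induced desilylation, driven by the strong Si–F bond and the good phenoxide leaving group, is fast for aryl silyl ethers and touches neither the methyl ethers nor the axis.

**Step 7**
Reactants: 12 4,4',6,6'-tetramethoxy-5,5'-dimethylbiphenyl-2,2'-diol; 13 acetic anhydride
Product: 14 4,4',6,6'-tetramethoxy-5,5'-dimethylbiphenyl-2,2'-diyl diacetate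
Conditions: Ac2O, pyridine, DMAP (cat.), CH2Cl2, rt
Reagents that add atoms: acetic anhydride, CC(=O)OC(C)=O
Why: DMAP-catalysed O-acetylation of phenols is general, and the small acylpyridinium electrophile should reach the C2 oxygens beside the axis without difficulty.

**Step 8**
Reactants: 14 4,4',6,6'-tetramethoxy-5,5'-dimethylbiphenyl-2,2'-diyl diacetate
Product: 15 contortin, 3,3'-diacetyl-4,4',6,6'-tetramethoxy-5,5'-dimethylbiphenyl-2,2'-diol (racemic)
Conditions: TiCl4 (5 equiv), CH2Cl2, 0 °C → rt; 1 M HCl
Reagents that add atoms: none
Why: Twofold Lewis acid Fries rearrangement: TiCl4 ionises each aryl acetate and the acylium unit is recaptured by the very electron-rich ring at C3, the only unsubstituted carbon (C1 ortho and C5 para to the oxygen are blocked), while the six-membered titanium chelate of the resulting ortho-hydroxy ketone provides the driving force and keeps the metal away from the C4 methyl ether.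

**Compound list**

1 | 3,5-dimethoxyphenol | COc1cc(O)cc(OC)c1 | starting material
2 | N,N-diethylcarbamoyl chloride | CCN(CC)C(Cl)=O | starting material
3 | 3,5-dimethoxyphenyl N,N-diethylcarbamate | CCN(CC)C(=O)Oc1cc(OC)cc(OC)c1 | intermediate
4 | 2-lithio-3,5-dimethoxyphenyl N,N-diethylcarbamate (formed in the flask) | CCN(CC)C(=O)Oc1cc(OC)cc(OC)c1[Li] | intermediate
5 | 4,4',6,6'-tetramethoxybiphenyl-2,2'-diyl bis(N,N-diethylcarbamate) | CCN(CC)C(=O)Oc1cc(OC)cc(OC)c1-c1c(OC(=O)N(CC)CC)cc(OC)cc1OC | intermediate
6 | 4,4',6,6'-tetramethoxybiphenyl-2,2'-diol | COc1cc(O)c(-c2c(O)cc(OC)cc2OC)c(OC)c1 | intermediate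
7 | triisopropylsilyl trifluoromethanesulfonate | CC(C)[Si](OS(=O)(=O)C(F)(F)F)(C(C)C)C(C)C | starting material
8 | 4,4',6,6'-tetramethoxy-2,2'-bis(triisopropylsilyloxy)biphenyl | COc1cc(O[Si](C(C)C)(C(C)C)C(C)C)c(-c2c(O[Si](C(C)C)(C(C)C)C(C)C)cc(OC)cc2OC)c(OC)c1 | intermediate
9 | iodomethane | CI | starting material
10 | 5,5'-dilithio-4,4',6,6'-tetramethoxy-2,2'-bis(triisopropylsilyloxy)biphenyl (formed in the flask) | COc1cc(O[Si](C(C)C)(C(C)C)C(C)C)c(-c2c(O[Si](C(C)C)(C(C)C)C(C)C)cc(OC)c([Li])c2OC)c(OC)c1[Li] | intermediate
11 | 4,4',6,6'-tetramethoxy-5,5'-dimethyl-2,2'-bis(triisopropylsilyloxy)biphenyl | COc1cc(O[Si](C(C)C)(C(C)C)C(C)C)c(-c2c(O[Si](C(C)C)(C(C)C)C(C)C)cc(OC)c(C)c2OC)c(OC)c1C | intermediate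
12 | 4,4',6,6'-tetramethoxy-5,5'-dimethylbiphenyl-2,2'-diol | COc1cc(O)c(-c2c(O)cc(OC)c(C)c2OC)c(OC)c1C | intermediate
13 | acetic anhydride | CC(=O)OC(C)=O | starting material
14 | 4,4',6,6'-tetramethoxy-5,5'-dimethylbiphenyl-2,2'-diyl diacetate | COc1cc(OC(C)=O)c(-c2c(OC(C)=O)cc(OC)c(C)c2OC)c(OC)c1C | intermediate
15 | contortin, 3,3'-diacetyl-4,4',6,6'-tetramethoxy-5,5'-dimethylbiphenyl-2,2'-diol (racemic) | COc1c(C)c(OC)c(-c2c(O)c(C(C)=O)c(OC)c(C)c2OC)c(O)c1C(C)=O | target

Total step count: 8. Longest linear sequence: 8 steps, from 1 to 15.

**Steps most likely to fail**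

**Step 2.**
- What may go wrong:
  - The carbamoyl group may migrate from oxygen to the lithiated carbon while the mixture warms.
  - The organocopper species may be protonated or chlorinated instead of coupled.
  - Bond formation to a fourfold ortho-substituted axis may be sluggish.
- Fallback: it sets out from 3. The same lithiation to 4 is quenched at −78 °C with I2, a trapping fast enough to outrun the carbamoyl shift, to give 2-iodo-3,5-dimethoxyphenyl N,N-diethylcarbamate F1. After isolation this iodide is dimerised in a classical Ullmann coupling (activated Cu powder, DMF, 150 °C). That reaction tolerates two ortho oxygen substituents and needs no carbanion. The route is rejoined at 5.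

**Step 5.**
- What may go wrong:
  - The second deprotonation may stay incomplete, so that only one ring is methylated.
  - Some metalation may occur at C3–H, followed by silyl migration from oxygen to carbon.
- Fallback: it sets out from 8 and fixes the site by electrophilic substitution instead of kinetic acidity. NBS (2 equiv, MeCN, 0 °C) should brominate each ring at C5, because C3 is shielded by the silyl ether. This gives 5,5'-dibromo-4,4',6,6'-tetramethoxy-2,2'-bis(triisopropylsilyloxy)biphenyl F2. A twofold Negishi methylation (MeZnCl, PdCl2(dppf) cat., THF, 60 °C) then forms the same two C5–CH3 bonds and returns to the route at 11.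

**Step 8.**
- What may go wrong:
  - The acetyl groups may be lost without recapture by the ring.
  - The reaction may stall after one migration.
  - The Lewis acid may cleave the C4 methyl ether next to the new ketone.
- Fallback: it sets out from 12 and builds the C3–acetyl bonds from a carbanion.
  - MOMCl and i-Pr2NEt in CH2Cl2 give 2,2'-bis(methoxymethoxy)-4,4',6,6'-tetramethoxy-5,5'-dimethylbiphenyl F3.
  - n-BuLi and TMEDA in THF at 0 °C metalate the only ring C–H, which lies between the acetal oxygen and the C4 methoxyl. This gives the 3,3'-dilithio bis(methoxymethyl) ether F4.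
  - Quenching with N-methoxy-N-methylacetamide (Weinreb ketone synthesis) gives 3,3'-diacetyl-2,2'-bis(methoxymethoxy)-4,4',6,6'-tetramethoxy-5,5'-dimethylbiphenyl F5.
  - HCl in MeOH at 40 °C removes the acetals, and the route is rejoined at 15.

**Further compounds**

F1 | step 2 | 2-iodo-3,5-dimethoxyphenyl N,N-diethylcarbamate | CCN(CC)C(=O)Oc1cc(OC)cc(OC)c1I
F2 | step 5 | 5,5'-dibromo-4,4',6,6'-tetramethoxy-2,2'-bis(triisopropylsilyloxy)biphenyl | COc1cc(O[Si](C(C)C)(C(C)C)C(C)C)c(-c2c(O[Si](C(C)C)(C(C)C)C(C)C)cc(OC)c(Br)c2OC)c(OC)c1Br
F3 | step 8 | 2,2'-bis(methoxymethoxy)-4,4',6,6'-tetramethoxy-5,5'-dimethylbiphenyl | COCOc1cc(OC)c(C)c(OC)c1-c1c(OCOC)cc(OC)c(C)c1OC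
F4 | step 8 | 3,3'-dilithio-2,2'-bis(methoxymethoxy)-4,4',6,6'-tetramethoxy-5,5'-dimethylbiphenyl | COCOc1c([Li])c(OC)c(C)c(OC)c1-c1c(OCOC)c([Li])c(OC)c(C)c1OC
F5 | step 8 | 3,3'-diacetyl-2,2'-bis(methoxymethoxy)-4,4',6,6'-tetramethoxy-5,5'-dimethylbiphenyl | COCOc1c(C(C)=O)c(OC)c(C)c(OC)c1-c1c(OCOC)c(C(C)=O)c(OC)c(C)c1OC
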